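**Retrosynthetic overview**
- The target is an achiral 1,3-diester of a 2-arylglycerol. Its two primary C–O ester bonds are cut first, giving isobutyric acid and 1,3-dichloro-2-(2-methoxy-4-methylphenyl)propan-2-ol, a masked bis-epoxide.
- The plan rests on the tertiary carbinol carbon bonded to C1 of the benzene ring. It bears two identical CH2O arms, so both C(carbinol)–CH2 bonds are cut together, back to the carbonyl carbon of methyl 2-methoxy-4-methylbenzoate and two chloromethyl carbenoid units from chloroiodomethane.
- The methoxy ester comes from 4-methylsalicylic acid by methylation of both oxygens.
- Ring order: the benzene ring is present from the first compound and no ring of the target is built. The only rings that close are two short-lived oxiranes in the last step, which reopen in the same flask.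

Key step: step 2

Remark: the target has no stereocenter, because the carbinol carbon carries two identical acyloxymethyl arms. Nothing needs stereocontrol, and the chiral transient intermediates of the last step are racemic and converge on the achiral product.

**Step 1**
Reactants: 1 4-methylsalicylic acid (2-hydroxy-4-methylbenzoic acid)
Product: 2 methyl 2-methoxy-4-methylbenzoate
Conditions: Me2SO4 (2.5 equiv), K2CO3 (3 equiv), acetone, reflux
Reagents that add atoms: dimethyl sulfate COS(=O)(=O)OC
Why: Twofold Williamson-type O-methylation (SN2 at the methyl group of dimethyl sulfate) of the carboxylate and the phenoxide, where excess K2CO3 in refluxing acetone should break the intramolecular hydrogen bond of the salicylate and carry the phenol through to the methyl ether.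

**Step 2**
Reactants: 2 methyl 2-methoxy-4-methylbenzoate; 3 chloroiodomethane
Product: 5 1,3-dichloro-2-(2-methoxy-4-methylphenyl)propan-2-ol, via 2-chloro-1-(2-methoxy-4-methylphenyl)ethan-1-one 4 (not isolated)
Conditions: 3 (3.0 equiv), MeLi·LiBr (2.8 equiv in Et2O, slow addition), THF, −78 °C; then AcOH/THF, −78 °C
Reagents that add atoms: none
Why: Iodine–lithium exchange between 3 and MeLi·LiBr gives LiCH2Cl in the presence of the ester, the carbenoid adds to the C=O of 2, and the lithium hemiketal expels LiOMe to leave chloromethyl ketone 4, which is a better electrophile than 2 and should capture the second LiCH2Cl at once, so that both C(carbinol)–CH2 bonds form in one flask. The closest known reaction type is the homologation of carboxylic esters with halomethyllithium carbenoids, in which excess reagent leads to bis(chloromethyl) carbinols. No ring is closed and no stereocenter arises, because the new carbinol carbon carries two identical CH2Cl groups. The step needs chemoselectivity for twofold carbenoid addition over α-elimination of LiCH2Cl, over direct attack of MeLi on the carbonyl group and over enolization of 4; slow addition of MeLi·LiBr to the ester in the presence of a slight excess of 3 at −78 °C should secure it, since exchange at iodine outpaces carbonyl addition, and the ortho methoxy oxygen of 2 can chelate lithium and guide the reagent to the carbonyl carbon. Protonation with AcOH at −78 °C keeps the lithium alkoxide of 5 from closing to a chloromethyl oxirane, and any such oxirane that does form is itself an intermediate of the next step and is not lost.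

**Step 3**
Reactants: 5 1,3-dichloro-2-(2-methoxy-4-methylphenyl)propan-2-ol; 6 isobutyric acid (2-methylpropanoic acid)
Product: 10 2-hydroxy-2-(2-methoxy-4-methylphenyl)propane-1,3-diyl bis(2-methylpropanoate), via 2-(chloromethyl)-2-(2-methoxy-4-methylphenyl)oxirane 7 (not isolated), via 3-chloro-2-hydroxy-2-(2-methoxy-4-methylphenyl)propyl 2-methylpropanoate 8 (not isolated), via [2-(2-methoxy-4-methylphenyl)oxiran-2-yl]methyl 2-methylpropanoate 9 (not isolated)
Conditions: 6 (3 equiv), Cs2CO3 (1.5 equiv), DMF, 23 °C; then 5, 75 °C
Reagents that add atoms: none
Why: Carboxylate alkylation by a halohydrin–epoxide relay, as in glycidyl ester and 1,3-diglyceride preparations: each chlorohydrin should close (3-exo-tet) to an oxirane that cesium isobutyrate opens by SN2 at the unsubstituted CH2, first through 7 and 8 and then through 9, while the buffered carboxylate medium leaves the tertiary benzylic OH free.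

**Compound list**
1 | 4-methylsalicylic acid (2-hydroxy-4-methylbenzoic acid) | Cc1ccc(C(=O)O)c(O)c1 | starting material
2 | methyl 2-methoxy-4-methylbenzoate | COc1cc(C)ccc1C(=O)OC | intermediate
3 | chloroiodomethane | ClCI | starting material
4 | 2-chloro-1-(2-methoxy-4-methylphenyl)ethan-1-one | COc1cc(C)ccc1C(=O)CCl | intermediate
5 | 1,3-dichloro-2-(2-methoxy-4-methylphenyl)propan-2-ol | COc1cc(C)ccc1C(O)(CCl)CCl | intermediate
6 | isobutyric acid (2-methylpropanoic acid) | CC(C)C(=O)O | starting material
7 | 2-(chloromethyl)-2-(2-methoxy-4-methylphenyl)oxirane (racemic) | COc1cc(C)ccc1C1(CCl)CO1 | intermediate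
8 | 3-chloro-2-hydroxy-2-(2-methoxy-4-methylphenyl)propyl 2-methylpropanoate (racemic) | COc1cc(C)ccc1C(O)(CCl)COC(=O)C(C)C | intermediate
9 | [2-(2-methoxy-4-methylphenyl)oxiran-2-yl]methyl 2-methylpropanoate (racemic) | COc1cc(C)ccc1C1(COC(=O)C(C)C)CO1 | intermediate
10 | 2-hydroxy-2-(2-methoxy-4-methylphenyl)propane-1,3-diyl bis(2-methylpropanoate) | COc1cc(C)ccc1C(O)(COC(=O)C(C)C)COC(=O)C(C)C | target

Total step count: 3
Longest linear sequence: 3 steps (1 → 2 → 5 → 10)

**Steps most likely to fail**

1. Step 2. The carbenoid may decompose by α-elimination faster than it adds to the electron-rich, ortho-substituted ester. The sequence may also stop after one addition if the tetrahedral intermediate does not collapse at −78 °C, or MeLi may attack the carbonyl group directly. Fallback, setting out from 2 and coming back at 5: the first C–C bond is made without a carbenoid. Trimethylsulfoxonium iodide and KOtBu in refluxing THF should acylate dimethylsulfoxonium methylide with 2 to give the stabilized ylide dimethylsulfoxonium 2-(2-methoxy-4-methylphenyl)-2-oxoethylide F1. HCl in THF at 65 °C should then convert this ylide, with loss of dimethyl sulfoxide, into chloromethyl ketone 4, which is now isolated. A single addition of LiCH2Cl to this activated ketone (3, MeLi·LiBr, THF, −78 °C, AcOH quench) should give 5.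

2. Step 3. The carboxylate may open the aryl-substituted oxiranes at the benzylic quaternary carbon instead of at CH2. The second displacement may also stall, or acyl transfer and ester cleavage may occur in the warm basic medium. Fallback, setting out from 5 and coming back at 10: the C–O bonds are formed with hydroxide and the acyl groups are put on afterwards. Aqueous NaOH in 1,4-dioxane at 80 °C should hydrolyse both chlorides through the same oxiranes to 2-(2-methoxy-4-methylphenyl)propane-1,2,3-triol F2. Isobutyryl chloride (2.2 equiv) with pyridine in CH2Cl2 at 0 °C should then acylate only the two primary hydroxyl groups, leaving the hindered tertiary benzylic one, to give 10.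

3. Step 1. Methylation may stop at the ester stage, because the phenol is hydrogen-bonded to the carbonyl group and is a poor nucleophile. Fallback, setting out from 1 and coming back at 2: the two methylations are separated and run by different mechanisms. Fischer esterification (MeOH, catalytic H2SO4, reflux) should give methyl 2-hydroxy-4-methylbenzoate F3. Alkylation of its free phenoxide with MeI and K2CO3 in DMF at 60 °C should then give 2.

**Further compounds**
F1 | step 2 | dimethylsulfoxonium 2-(2-methoxy-4-methylphenyl)-2-oxoethylide | COc1cc(C)ccc1C(=O)C=S(C)(C)=O
F2 | step 3 | 2-(2-methoxy-4-methylphenyl)propane-1,2,3-triol | COc1cc(C)ccc1C(O)(CO)CO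
F3 | step 1 | methyl 2-hydroxy-4-methylbenzoate | Cc1ccc(C(=O)OC)c(O)c1
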